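## Retrosynthetic overview

1. Rings: A = prenylphenol ring, B = central trimethoxybenzene, C = phenyl. The last bond made is the A–B biaryl bond (C-1 of A to C-1' of B). Rings B–C enter as 2,3,5-trimethoxybiphenyl, a plain C–H compound. Ring A enters dearomatised and umpoled, as the p-quinone monoketal 4,4-dimethoxy-3-prenylcyclohexa-2,5-dienone.
2. Enabling feature: C-1' is the only carbon of ring B flanked by two methoxy groups (2'-OMe and 6'-OMe), so its C–H is the most acidic, doubly chelating site. In ring A the phenolic oxygen on C-4 stands para to C-1, so ring A is a latent p-quinone in which C-1 can be a carbonyl carbon.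
3. One flask (lithiation, 1,2-addition, ketal hydrolysis, zinc re-aromatisation) should give the unprotected natural product. The hindered bond needs no halide, boron, palladium or phenol protecting group.
4. Monoketal: 1,4-dimethoxybenzene → ortho-lithiation/prenylation → anodic bisketal → regioselective monohydrolysis. Biphenyl: 5-bromovanillin → Dakin oxidation → O-methylation → Suzuki–Miyaura coupling with phenylboronic acid.
5. No ring is built, since all three benzene rings are purchased. Only ring A is dearomatised (at the anode) and re-aromatised (by zinc) along the route.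

Key step: step 7

Remark: the target has no stereocentre, and its biaryl axes carry ortho substituents on ring B only and rotate freely. The compound is therefore achiral and no enantiomer has to be selected.

## Route

Step 1
Reactants: 1 5-bromovanillin (3-bromo-4-hydroxy-5-methoxybenzaldehyde)
Product: 2 2-bromo-6-methoxybenzene-1,4-diol
Conditions: 30% H2O2, NaOH, H2O, 0 °C → rt, N2; then HCl
Reagents that add atoms: hydrogen peroxide OO
Why: Dakin oxidation, in which the para-hydroxy group speeds aryl migration in the peroxide adduct, the aryl formate is saponified in situ, and the aryl bromide and methyl ether are inert to alkaline peroxide.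

Step 2
Reactants: 2 2-bromo-6-methoxybenzene-1,4-diol
Product: 3 1-bromo-2,3,5-trimethoxybenzene
Conditions: MeI, K2CO3, DMF, rt, N2
Reagents that add atoms: iodomethane CI
Why: Williamson ether synthesis, in which both phenoxides are methylated by SN2 on iodomethane and nothing else in 2 can be alkylated.

Step 3
Reactants: 3 1-bromo-2,3,5-trimethoxybenzene; 4 phenylboronic acid
Product: 5 2,3,5-trimethoxybiphenyl
Conditions: Pd(PPh3)4 (3 mol %), K2CO3, DME/H2O, 85 °C
Reagents that add atoms: none
Why: Suzuki–Miyaura coupling of an aryl bromide with one ortho-methoxy group and an unhindered boronic acid, a routine case that puts ring C at the position of ring B that neither lithiation nor electrophilic substitution would reach.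

Step 4
Reactants: 6 1,4-dimethoxybenzene; 7 prenyl bromide (1-bromo-3-methylbut-2-ene)
Product: 9 1,4-dimethoxy-2-(3-methylbut-2-en-1-yl)benzene, via 2,5-dimethoxyphenyllithium 8 (not isolated)
Conditions: n-BuLi, TMEDA, THF, 0 °C → rt; CuBr·SMe2 (10 mol %), 7, −78 °C → rt
Reagents that add atoms: none
Why: Directed ortho-metalation followed by copper-catalysed allylic substitution at the primary carbon of prenyl bromide, where all four ring C–H bonds of 6 are equivalent so only one aryllithium can form.

Step 5
Reactants: 9 1,4-dimethoxy-2-(3-methylbut-2-en-1-yl)benzene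
Product: 10 3,3,6,6-tetramethoxy-1-(3-methylbut-2-en-1-yl)cyclohexa-1,4-diene
Conditions: undivided cell, Pt anode, Pt cathode, constant current, 1% KOH/MeOH, 0 °C
Reagents that add atoms: methanol CO
Why: Anodic dearomatising bis-methoxylation of a hydroquinone dimethyl ether to its quinone bisketal, a long-established electrosynthesis in which the dimethoxyarene is by far the most easily oxidised π-system of 9, methoxide adds at the two oxygen-bearing ring carbons, the isolated trisubstituted alkene should stay untouched, and the cathode only evolves hydrogen.

Step 6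
Reactants: 10 3,3,6,6-tetramethoxy-1-(3-methylbut-2-en-1-yl)cyclohexa-1,4-diene
Product: 11 4,4-dimethoxy-3-(3-methylbut-2-en-1-yl)cyclohexa-2,5-dien-1-one
Conditions: AcOH/H2O/THF, 0 °C
Reagents that add atoms: water O
Why: Regioselective acid-catalysed monohydrolysis of a quinone bisketal, in which rate-determining loss of methanol gives a methoxy-stabilised cyclohexadienyl cation whose charge also sits on the two ring carbons next to the other ketal, so only ionisation of the ketal remote from the prenyl group puts charge on the alkyl-bearing carbon and that ketal should go first, while the enone formed slows a second hydrolysis.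

Step 7
Reactants: 5 2,3,5-trimethoxybiphenyl; 11 4,4-dimethoxy-3-(3-methylbut-2-en-1-yl)cyclohexa-2,5-dien-1-one
Product: 15 sanshamycin B, via aryllithium 12 (not isolated), via quinol ketal 13 (not isolated), via p-quinol 14 (not isolated)
Conditions: n-BuLi (1.0 equiv), THF, 0 °C → rt; 11, THF, −78 °C; AcOH/H2O, 0 °C → rt; Zn dust, rt (one pot)
Reagents that add atoms: water O
Why: n-BuLi removes the one proton of ring B that lies between two methoxy groups (directed ortho-metalation with both oxygens binding lithium, whereas the other ring-B C–H has a single methoxy neighbour and is shielded by ring C), so nucleophile 12 forms at exactly the carbon that electrophilic or oxidative couplings would avoid. 12 then adds 1,2 to the only carbonyl group of 11, which is flanked by two CH groups and so stays accessible even to a 2,6-dimethoxyaryl nucleophile; this is the known addition of aryllithiums to quinone monoketals, and it makes the di-ortho-substituted biaryl bond as a simple carbonyl addition. Dilute acetic acid hydrolyses the ketal of 13 through a methoxy-stabilised dienyl cation captured irreversibly by water, giving p-quinol 14, after which zinc transfers two electrons to the dienone, hydroxide leaves from the para carbon and ring A re-aromatises (known reductive aromatisation of p-quinols to phenols). No ring is closed, and the carbinol carbon of 13 and 14 is a stereocentre formed as a racemate that becomes planar again in 15, so no stereocontrol is needed. The selectivities required are the site of metalation (secured by the two flanking OMe groups), 1,2-addition over 1,4-addition and over deprotonation of the doubly allylic CH2 (hard aryllithium, −78 °C, unhindered C=O), the ortho relation of prenyl and OH (fixed because the ketal of 11 stands next to the prenyl-bearing carbon) and survival of the alkene and the acid-sensitive o-prenylphenol (no strong acid, oxidant or metal hydride is present).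

## Compound list

1 | 5-bromovanillin | COc1cc(C=O)cc(Br)c1O | starting material
2 | 2-bromo-6-methoxybenzene-1,4-diol | COc1cc(O)cc(Br)c1O | intermediate
3 | 1-bromo-2,3,5-trimethoxybenzene | COc1cc(Br)c(OC)c(OC)c1 | intermediate
4 | phenylboronic acid | OB(O)c1ccccc1 | starting material
5 | 2,3,5-trimethoxybiphenyl | COc1cc(OC)c(OC)c(-c2ccccc2)c1 | intermediate
6 | 1,4-dimethoxybenzene | COc1ccc(OC)cc1 | starting material
7 | prenyl bromide | CC(C)=CCBr | starting material
8 | 2,5-dimethoxyphenyllithium (not isolated) | [Li]c1cc(OC)ccc1OC | intermediate
9 | 1,4-dimethoxy-2-(3-methylbut-2-en-1-yl)benzene | COc1ccc(OC)c(CC=C(C)C)c1 | intermediate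
10 | 3,3,6,6-tetramethoxy-1-(3-methylbut-2-en-1-yl)cyclohexa-1,4-diene | COC1(OC)C=CC(OC)(OC)C(CC=C(C)C)=C1 | intermediate
11 | 4,4-dimethoxy-3-(3-methylbut-2-en-1-yl)cyclohexa-2,5-dien-1-one | COC1(OC)C=CC(=O)C=C1CC=C(C)C | intermediate
12 | (2,3,5-trimethoxybiphenyl-4-yl)lithium (not isolated) | [Li]c1c(OC)cc(-c2ccccc2)c(OC)c1OC | intermediate
13 | (±)-4,4-dimethoxy-3-(3-methylbut-2-en-1-yl)-1-(2,3,5-trimethoxybiphenyl-4-yl)cyclohexa-2,5-dien-1-ol (formed as lithium alkoxide, shown protonated, not isolated) | COc1cc(-c2ccccc2)c(OC)c(OC)c1C1(O)C=CC(OC)(OC)C(CC=C(C)C)=C1 | intermediate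
14 | (±)-4-hydroxy-2-(3-methylbut-2-en-1-yl)-4-(2,3,5-trimethoxybiphenyl-4-yl)cyclohexa-2,5-dien-1-one (not isolated) | COc1cc(-c2ccccc2)c(OC)c(OC)c1C1(O)C=CC(=O)C(CC=C(C)C)=C1 | intermediate
15 | sanshamycin B (2',3',6'-trimethoxy-3-(3-methylbut-2-en-1-yl)-p-terphenyl-4-ol, achiral) | COc1cc(-c2ccccc2)c(OC)c(OC)c1-c1ccc(O)c(CC=C(C)C)c1 | target

## Step count and risks

Total step count: 7. Longest linear sequence: 4 (steps 1, 2, 3, 7 or steps 4, 5, 6, 7).

**Step 7.**
- What may go wrong:
  - The hindered, basic aryllithium may deprotonate the doubly allylic CH2 of the dienone.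
  - It may transfer an electron instead of adding to the carbonyl group.
  - In the acid phase the tertiary bis-allylic hydroxyl group may be lost before the ketal is hydrolysed. Reduction would then expel methoxide instead of hydroxide, or the cation would decay by proton loss.
- Fallback (palladium cross-coupling and late prenylation), which sets out from 5 and comes back at 15:
  - Aryllithium 12, made from 5 as above, is quenched with iodine to give 4-iodo-2,3,5-trimethoxybiphenyl F1.
  - Suzuki–Miyaura coupling of F1 with purchased 4-hydroxyphenylboronic acid pinacol ester F2 (Pd(OAc)2/SPhos, K3PO4, dioxane/H2O, 90 °C) should give 2',3',6'-trimethoxy-p-terphenyl-4-ol F3.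
  - ortho-C-Prenylation of the sodium phenoxide of F3 with 7 (NaH, toluene) should give 15. The non-polar medium favours C- over O-alkylation, and the two ortho positions are equivalent.

**Step 6.**
- What may go wrong: hydrolysis may start at the ketal next to the prenyl group, or it may run on to the quinone.
- Fallback (regiochemistry fixed by phenol oxidation instead of by hydrolysis), which sets out from 7 and comes back at 11:
  - Purchased 4-methoxyphenol F4 is silylated (TIPSCl, imidazole, DMF) to triisopropyl(4-methoxyphenoxy)silane F5.
  - The bulky silyl ether does not direct metalation, so s-BuLi/TMEDA should lithiate next to the methoxy group to give [2-methoxy-5-(triisopropylsilyloxy)phenyl]lithium F6.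
  - F6 is alkylated by 7 (cat. CuBr·SMe2) to triisopropyl[4-methoxy-3-(3-methylbut-2-en-1-yl)phenoxy]silane F7.
  - TBAF frees 4-methoxy-3-(3-methylbut-2-en-1-yl)phenol F8.
  - Oxidative dearomatisation of F8 with PhI(OAc)2 in MeOH at 0 °C should give 11. This is the only possible monoketal, because the carbonyl oxygen is the former phenol oxygen.

**Step 5.**
- What may go wrong: anodic attack on the side chain, either as methoxylation at the benzylic/allylic CH2 after proton loss from the radical cation or as oxidation of the alkene.
- Fallback (electrolysis before the alkene is present), which sets out from 7 and comes back at 10: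
  - Purchased 2-bromo-1,4-dimethoxybenzene F9 is electrolysed in KOH/MeOH as in step 5 to give 1-bromo-3,3,6,6-tetramethoxycyclohexa-1,4-diene F10.
  - Bromine–lithium exchange (n-BuLi, THF, −78 °C) gives (3,3,6,6-tetramethoxycyclohexa-1,4-dien-1-yl)lithium F11.
  - Copper-catalysed allylic alkylation of F11 with 7 should give 10.

## Further compounds

F1 | step 7 | 4-iodo-2,3,5-trimethoxybiphenyl | COc1cc(-c2ccccc2)c(OC)c(OC)c1I
F2 | step 7 | 4-hydroxyphenylboronic acid pinacol ester (purchased) | CC1(C)OB(c2ccc(O)cc2)OC1(C)C
F3 | step 7 | 2',3',6'-trimethoxy-p-terphenyl-4-ol | COc1cc(-c2ccccc2)c(OC)c(OC)c1-c1ccc(O)cc1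
F4 | step 6 | 4-methoxyphenol (purchased) | COc1ccc(O)cc1
F5 | step 6 | triisopropyl(4-methoxyphenoxy)silane | COc1ccc(O[Si](C(C)C)(C(C)C)C(C)C)cc1
F6 | step 6 | [2-methoxy-5-(triisopropylsilyloxy)phenyl]lithium | [Li]c1cc(O[Si](C(C)C)(C(C)C)C(C)C)ccc1OC
F7 | step 6 | triisopropyl[4-methoxy-3-(3-methylbut-2-en-1-yl)phenoxy]silane | COc1ccc(O[Si](C(C)C)(C(C)C)C(C)C)cc1CC=C(C)C
F8 | step 6 | 4-methoxy-3-(3-methylbut-2-en-1-yl)phenol | COc1ccc(O)cc1CC=C(C)C
F9 | step 5 | 2-bromo-1,4-dimethoxybenzene (purchased) | COc1ccc(OC)c(Br)c1
F10 | step 5 | 1-bromo-3,3,6,6-tetramethoxycyclohexa-1,4-diene | COC1(OC)C=CC(OC)(OC)C(Br)=C1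
F11 | step 5 | (3,3,6,6-tetramethoxycyclohexa-1,4-dien-1-yl)lithium | COC1(OC)C=CC(OC)(OC)C([Li])=C1
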